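## Retrosynthetic overview
1. The target comes from its tris-MOM ether. The C5 hydroxyl comes from the C5–H bond of a 7-oxygenated 8-alkylflavanone (ketone-directed C–H borylation, then a boron-to-oxygen aryl shift), so ring A needs only the two oxygens of resorcinol.
2. The C2–C1' bond and the C2 centre come from a rhodium-catalysed asymmetric 1,4-addition of a ring B boronic acid (from resorcinol) to an 8-alkylchromone.
3. Ring C is the only ring that is built. It comes from a 2-hydroxyacetophenone and a one-carbon amide acetal, and the acetyl group comes from ortho-lithiation of the 2-alkylresorcinol bis-MOM ether. Closure is possible only through the oxygen next to the side chain.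
4. The key disconnection is C8–C1''. It is a 1,2-aryl shift from boron to carbon between a 2,6-dioxygenated arylboronate and the diazoalkane released from a lactol-derived sulfonylhydrazone, followed by protodeboronation.
5. The side chain comes from (S)-β-methyl-γ-butyrolactone and prenyl bromide by trans-selective enolate alkylation. Ring order: A and B are bought as resorcinol, the lactone ring is opened in step 3, ring C is closed in step 6, and ring B is attached in step 9.

Assumption: (S)-4-methyldihydrofuran-2(3H)-one is bought enantiopure; labels used are C1'' (benzylic CH2), C2'' (CH bearing prenyl), C3'' (CH bearing CH3), C4'' (CH2OH), SC = the (2R)-2-[(2S)-1-hydroxypropan-2-yl]-5-methylhex-4-en-1-yl side chain, MOM = CH2OCH3, Bpin = 4,4,5,5-tetramethyl-1,3,2-dioxaborolan-2-yl.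

## Route

Step 1
Reactants: 1 resorcinol
Product: 2 1,3-bis(methoxymethoxy)benzene
Conditions: MOMCl (2.5 equiv), K2CO3, acetone, 0 °C to rt
Reagents that add atoms: chloromethyl methyl ether (MOMCl), COCCl
Why: Williamson-type O-alkylation of both phenoxides gives the bis-acetal, which later serves both as protecting group and as ortho-directing group for rings A and B, and no stereocentre is formed.

Step 2
Reactants: 3 (S)-4-methyldihydrofuran-2(3H)-one; 4 1-bromo-3-methylbut-2-ene (prenyl bromide)
Product: 5 (3S,4S)-4-methyl-3-(3-methylbut-2-en-1-yl)dihydrofuran-2(3H)-one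
Conditions: LiN(i-Pr)2 (1.05 equiv), THF, −78 °C; 4, DMPU, −78 to −30 °C
Reagents that add atoms: none
Why: Kinetic lactone enolate alkylation (SN2 on the primary allylic bromide) takes place on the ring face anti to the C4 methyl group, so the new centre (C2'' of the target) is set trans to the bought centre C3'' with the usual selectivity of about 10:1 or better.

Step 3
Reactants: 5 (3S,4S)-4-methyl-3-(3-methylbut-2-en-1-yl)dihydrofuran-2(3H)-one
Product: 7 (E)-N'-[(2S,3S)-4-hydroxy-3-methyl-2-(3-methylbut-2-en-1-yl)butylidene]-2-(trifluoromethyl)benzenesulfonohydrazide, via lactol 6 (not isolated)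
Conditions: i-Bu2AlH (1.1 equiv), CH2Cl2, −78 °C; aq. potassium sodium tartrate; crude 6, 2-(CF3)C6H4SO2NHNH2, MeOH, 0 °C to rt
Reagents that add atoms: 2-(trifluoromethyl)benzenesulfonohydrazide, NNS(=O)(=O)c1ccccc1C(F)(F)F
Why: Partial lactone reduction stops at the tetrahedral aluminium hemiacetal at −78 °C, and the lactol condenses through its open hydroxy aldehyde form with the sulfonyl hydrazide under neutral conditions (hydrazone formation), which leaves the α-stereocentre untouched.

Step 4
Reactants: 2 1,3-bis(methoxymethoxy)benzene; 7 the hydroxy sulfonylhydrazone of step 3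
Product: 11 (2S,3R)-3-[2,6-bis(methoxymethoxy)benzyl]-2,6-dimethylhept-5-en-1-ol, via dimethyl arylboronate 8 (not isolated), via boron-tethered diazoalkane 9 (not isolated), via 3-aryl-1,2-oxaborinane 10 (not isolated)
Conditions: 2 (2.0 equiv), n-BuLi, THF, 0 °C; B(OMe)3, −78 °C to rt; Me3SiCl (2.0 equiv); 7 (1.0 equiv), Cs2CO3 (2.5 equiv), 1,4-dioxane, 45 °C; then H2O, 100 °C
Reagents that add atoms: trimethyl borate, COB(OC)OC (boron and methoxy groups of 8, 9 and 10 only; no atom of it stays in 11)
Why: Proposed new method: a hydroxyl-tethered, low-temperature version of the metal-free reductive coupling of sulfonylhydrazones with boronic acids (Barluenga–Valdés coupling, the closest known reaction type, not shown so far for lactol-derived hydroxy hydrazones, for a boron tether or for 2,6-dialkoxyaryl boron reagents), in which the C4'' hydroxyl of 7 exchanges with a methoxy group of 8, Cs2CO3 removes only the N–H proton and the electron-poor sulfinate leaves at 45 °C (Bamford–Stevens step) to give 9, the diazo carbon attacks the tethered boron through a six-membered ate complex faster than it can undergo a hydride shift or be captured by the hydroxyl, the electron-rich aryl group then shifts 1,2 from boron to carbon as N2 leaves and forms the C8–C1'' bond in 10, and hot aqueous carbonate protodeboronates the benzylic C–B bond, while C2'' and C3'' are never deprotonated and keep their configuration.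

Step 5
Reactants: 11 (2S,3R)-3-[2,6-bis(methoxymethoxy)benzyl]-2,6-dimethylhept-5-en-1-ol; 12 N-methoxy-N-methylacetamide
Product: 14 1-[2-hydroxy-4-(methoxymethoxy)-3-SC-phenyl]ethan-1-one, via bis-MOM ketone 13 (not isolated)
Conditions: n-BuLi (2.3 equiv), TMEDA, THF, 0 °C; 12, −78 to 0 °C; aq. NH4Cl; crude 13, p-TsOH·H2O (10 mol%), MeOH, rt
Reagents that add atoms: none
Why: Directed ortho-metalation next to a MOM ether (the alkoxide forms first and the two open ortho positions are equivalent) followed by the Weinreb ketone synthesis gives 13 without over-addition, and mild acid methanolysis removes only the MOM group squeezed between acetyl and alkyl groups, which ends as a hydrogen-bonded phenol.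

Step 6
Reactants: 14 1-[2-hydroxy-4-(methoxymethoxy)-3-SC-phenyl]ethan-1-one; 15 N,N-dimethylformamide dimethyl acetal
Product: 17 7-(methoxymethoxy)-8-SC-4H-chromen-4-one, via enaminone 16 (not isolated)
Conditions: 15 (3 equiv), toluene, 95 °C; evaporation with MeOH chase; AcOH, 60 °C
Reagents that add atoms: none
Why: Condensation of the methyl ketone with the amide acetal gives the enaminone, and acid-promoted addition–elimination of the free ortho phenol closes ring C (enaminone route to chromones), the 8-substitution pattern being fixed because only the oxygen next to the side chain is free.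

Step 7
Reactants: 2 1,3-bis(methoxymethoxy)benzene
Product: 18 1-bromo-2,4-bis(methoxymethoxy)benzene
Conditions: NBS (1.0 equiv), MeCN, 0 °C
Reagents that add atoms: N-bromosuccinimide, O=C1CCC(=O)N1Br
Why: Electrophilic aromatic bromination goes para to one MOM ether and ortho to the other, because the position between the two ethers is too hindered.

Step 8
Reactants: 18 1-bromo-2,4-bis(methoxymethoxy)benzene
Product: 19 [2,4-bis(methoxymethoxy)phenyl]boronic acid
Conditions: n-BuLi, THF, −78 °C; B(Oi-Pr)3, −78 °C to rt; aq. NH4Cl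
Reagents that add atoms: triisopropyl borate, CC(C)OB(OC(C)C)OC(C)C (boron); water, O (both OH oxygens)
Why: Bromine–lithium exchange, borate trapping and mild hydrolysis are the standard arylboronic acid synthesis and keep the MOM ethers intact.

Step 9
Reactants: 17 7-(methoxymethoxy)-8-SC-4H-chromen-4-one; 19 [2,4-bis(methoxymethoxy)phenyl]boronic acid
Product: 20 (2S)-2-[2,4-bis(methoxymethoxy)phenyl]-7-(methoxymethoxy)-8-SC-2,3-dihydro-4H-chromen-4-one
Conditions: 19 (2.5 equiv), [RhCl(C2H4)2]2 (1.5 mol%), (S)-MeO-F12-BIPHEP (3.3 mol%), KOH (10 mol%), toluene–H2O 10:1, 25 °C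
Reagents that add atoms: none
Why: In this Hayashi–Miyaura reaction the aryl–rhodium species bearing the electron-poor chiral bisphosphine inserts the chromone C2=C3 bond on one face and the resulting oxa-π-allyl is hydrolysed, so catalyst control sets C2 as S (the same face model by which (S)-biaryl bisphosphines give (S)-3-arylcyclohexanones) independently of the remote side-chain centres.

Step 10
Reactants: 20 (2S)-2-[2,4-bis(methoxymethoxy)phenyl]-7-(methoxymethoxy)-8-SC-2,3-dihydro-4H-chromen-4-one
Product: 22 (2S)-2-[2,4-bis(methoxymethoxy)phenyl]-5-hydroxy-7-(methoxymethoxy)-8-SC-2,3-dihydro-4H-chromen-4-one, via bis-boryl flavanone 21 (not isolated)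
Conditions: B2pin2 (1.5 equiv), [Ir(OMe)(cod)]2 (3 mol%), AsPh3 (12 mol%), octane, 110 °C; then 30% H2O2, pH 7 phosphate buffer, THF, 0 °C
Reagents that add atoms: bis(pinacolato)diboron, CC1(C)OB(OC1(C)C)B1OC(C)(C)C(C)(C)O1 (Bpin groups of 21); hydrogen peroxide, OO (oxygen at C5 of 22)
Why: Ketone-directed iridium-catalysed ortho C–H borylation reaches the only C–H bond ortho to the chromanone carbonyl (C5) while the alcohol is masked in the flask as its borate, and buffered peroxide turns C–B into C–O by a 1,2-aryl shift from boron to oxygen under conditions too mild to open ring C or touch C2.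

Step 11
Reactants: 22 (2S)-2-[2,4-bis(methoxymethoxy)phenyl]-5-hydroxy-7-(methoxymethoxy)-8-SC-2,3-dihydro-4H-chromen-4-one
Product: 23 (2S)-2-(2,4-dihydroxyphenyl)-5,7-dihydroxy-8-[(2R)-2-[(2S)-1-hydroxypropan-2-yl]-5-methylhex-4-en-1-yl]-2,3-dihydro-4H-chromen-4-one
Conditions: HCl (1.25 M in MeOH), 0 °C to rt
Reagents that add atoms: none
Why: Acid-catalysed acetal exchange with methanol removes the three aryl MOM ethers at or below room temperature, where the trisubstituted alkene and the C2 centre are kept.

## Compound list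
1 | resorcinol (benzene-1,3-diol) | Oc1cccc(O)c1 | starting material
2 | 1,3-bis(methoxymethoxy)benzene | COCOc1cccc(OCOC)c1 | intermediate
3 | (S)-4-methyldihydrofuran-2(3H)-one | O=C1C[C@H](C)CO1 | starting material
4 | 1-bromo-3-methylbut-2-ene (prenyl bromide) | CC(C)=CCBr | starting material
5 | (3S,4S)-4-methyl-3-(3-methylbut-2-en-1-yl)dihydrofuran-2(3H)-one (trans) | CC(C)=CC[C@H](C1=O)[C@H](C)CO1 | intermediate
6 | (3S,4S)-4-methyl-3-(3-methylbut-2-en-1-yl)tetrahydrofuran-2-ol, anomer mixture (not isolated) | CC(C)=CC[C@H](C1O)[C@H](C)CO1 | intermediate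
7 | (E)-N'-[(2S,3S)-4-hydroxy-3-methyl-2-(3-methylbut-2-en-1-yl)butylidene]-2-(trifluoromethyl)benzenesulfonohydrazide | CC(C)=CC[C@H](/C=N/NS(=O)(=O)c1ccccc1C(F)(F)F)[C@H](C)CO | intermediate
8 | dimethyl [2,6-bis(methoxymethoxy)phenyl]boronate (not isolated) | COB(OC)c1c(OCOC)cccc1OCOC | intermediate
9 | methyl (2S,3S)-4-diazo-2-methyl-3-(3-methylbut-2-en-1-yl)butyl [2,6-bis(methoxymethoxy)phenyl]boronate (not isolated) | CC(C)=CC[C@H](C=[N+]=[N-])[C@H](C)COB(OC)c1c(OCOC)cccc1OCOC | intermediate
10 | (4R,5S)-3-[2,6-bis(methoxymethoxy)phenyl]-2-methoxy-5-methyl-4-(3-methylbut-2-en-1-yl)-1,2-oxaborinane, mixture at C3 (not isolated) | CC(C)=CC[C@H](C(c1c(OCOC)cccc1OCOC)B2OC)[C@H](C)CO2 | intermediate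
11 | (2S,3R)-3-[2,6-bis(methoxymethoxy)benzyl]-2,6-dimethylhept-5-en-1-ol | CC(C)=CC[C@H](Cc1c(OCOC)cccc1OCOC)[C@H](C)CO | intermediate
12 | N-methoxy-N-methylacetamide | CC(=O)N(C)OC | starting material
13 | 1-[2,4-bis(methoxymethoxy)-3-SC-phenyl]ethan-1-one (not isolated) | CC(C)=CC[C@H](Cc1c(OCOC)ccc(C(C)=O)c1OCOC)[C@H](C)CO | intermediate
14 | 1-[2-hydroxy-4-(methoxymethoxy)-3-SC-phenyl]ethan-1-one | CC(C)=CC[C@H](Cc1c(OCOC)ccc(C(C)=O)c1O)[C@H](C)CO | intermediate
15 | N,N-dimethylformamide dimethyl acetal | COC(OC)N(C)C | starting material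
16 | (E)-3-(dimethylamino)-1-[2-hydroxy-4-(methoxymethoxy)-3-SC-phenyl]prop-2-en-1-one (not isolated) | CC(C)=CC[C@H](Cc1c(OCOC)ccc(C(=O)/C=C/N(C)C)c1O)[C@H](C)CO | intermediate
17 | 7-(methoxymethoxy)-8-SC-4H-chromen-4-one | CC(C)=CC[C@H](Cc1c(OCOC)ccc2c1OC=CC2=O)[C@H](C)CO | intermediate
18 | 1-bromo-2,4-bis(methoxymethoxy)benzene | COCOc1ccc(Br)c(OCOC)c1 | intermediate
19 | [2,4-bis(methoxymethoxy)phenyl]boronic acid | OB(O)c1ccc(OCOC)cc1OCOC | intermediate
20 | (2S)-2-[2,4-bis(methoxymethoxy)phenyl]-7-(methoxymethoxy)-8-SC-2,3-dihydro-4H-chromen-4-one | CC(C)=CC[C@H](Cc1c(OCOC)ccc2c1O[C@H](c1ccc(OCOC)cc1OCOC)CC2=O)[C@H](C)CO | intermediate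
21 | 5-Bpin derivative of 20 with the C4'' oxygen carried as O-Bpin (not isolated) | CC(C)=CC[C@H](Cc1c(OCOC)cc(B3OC(C)(C)C(C)(C)O3)c2c1O[C@H](c1ccc(OCOC)cc1OCOC)CC2=O)[C@H](C)COB1OC(C)(C)C(C)(C)O1 | intermediate
22 | (2S)-2-[2,4-bis(methoxymethoxy)phenyl]-5-hydroxy-7-(methoxymethoxy)-8-SC-2,3-dihydro-4H-chromen-4-one | CC(C)=CC[C@H](Cc1c(OCOC)cc(O)c2c1O[C@H](c1ccc(OCOC)cc1OCOC)CC2=O)[C@H](C)CO | intermediate
23 | (2S)-2-(2,4-dihydroxyphenyl)-5,7-dihydroxy-8-[(2R)-2-[(2S)-1-hydroxypropan-2-yl]-5-methylhex-4-en-1-yl]-2,3-dihydro-4H-chromen-4-one | CC(C)=CC[C@H](Cc1c(O)cc(O)c2c1O[C@H](c1ccc(O)cc1O)CC2=O)[C@H](C)CO | target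

## Step count and risks
Total step count: 11.
Longest linear sequence: 8 steps (2, 3, 4, 5, 6, 9, 10, 11), from 3 to 23.

The three steps most likely to fail are steps 4, 9 and 10.

**Step 4 (the new step).**
- Risks: the hindered boronate 8 may be lost before it captures the diazoalkane. The diazoalkane may undergo a hydride shift or close to a tetrahydrofuran. Oxaborinane 10 may protodeboronate slowly.
- Fallback: it sets out from 2 and 5 and comes back at 11.
- Lactone 5 is reduced to lactol 6 as in step 3. Compound 2 is lithiated (n-BuLi, THF, 0 °C), and 2.2 equiv of it are added to 6 at −78 °C (1,2-addition to the open hydroxy aldehyde). This gives (2S,3S)-1-[2,6-bis(methoxymethoxy)phenyl]-3-methyl-2-(3-methylbut-2-en-1-yl)butane-1,4-diol F1 as a mixture at the carbinol carbon.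
- Li in NH3(l)/THF at −78 °C with an NH4Cl quench then cleaves the benzylic C–O bond (dissolving-metal deoxygenation of a benzylic alcohol). The alkene, the MOM ethers and both stereocentres are left alone, and 11 is obtained.

**Step 9.**
- Risks: the ortho-alkoxy, electron-rich boronic acid 19 may protodeboronate faster than it transmetalates. The electron-rich chromone is also a sluggish acceptor.
- Fallback: it sets out from 14 and 18 and comes back at 20.
- Bromide 18 is converted (n-BuLi, then DMF) into 2,4-bis(methoxymethoxy)benzaldehyde F2. Claisen–Schmidt condensation of 14 with the aldehyde (KOH, EtOH, rt) gives the (E)-2'-hydroxychalcone F3.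
- NaOAc in refluxing EtOH closes ring C by oxa-Michael addition to a roughly 1:1 mixture of 20 and its (2R)-epimer F4. The two are diastereomers because of the side chain and are separated by preparative HPLC. The unwanted epimer is re-equilibrated with base through the chalcone and recycled.

**Step 10.**
- Risks: the directed borylation may need excess substrate. It may compete with borylation at C6 or on ring B, or it may hydroborate the alkene.
- Fallback: it sets out from 11 and comes back at 22.
- Sterically controlled borylation of 11 ([Ir(OMe)(cod)]2, 4,4'-di-tert-butyl-2,2'-bipyridine, B2pin2) hits the only C–H bond without an ortho substituent. Peroxide work-up gives 3,5-bis(methoxymethoxy)-4-SC-phenol F5. MeI/K2CO3 gives the aryl methyl ether F6.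
- The conditions of steps 5, 6 and 9 then give in turn 1-[2-hydroxy-6-methoxy-4-(methoxymethoxy)-3-SC-phenyl]ethan-1-one F7, 5-methoxy-7-(methoxymethoxy)-8-SC-4H-chromen-4-one F8 and the (2S)-5-methoxyflavanone F9.
- Chelation-assisted cleavage of the methoxy group peri to the carbonyl with MgI2·OEt2 in THF gives 22.

## Further compounds
F1 | step 4 | (2S,3S)-1-[2,6-bis(methoxymethoxy)phenyl]-3-methyl-2-(3-methylbut-2-en-1-yl)butane-1,4-diol (mixture at C1) | CC(C)=CC[C@H](C(O)c1c(OCOC)cccc1OCOC)[C@H](C)CO
F2 | step 9 | 2,4-bis(methoxymethoxy)benzaldehyde | COCOc1ccc(C=O)c(OCOC)c1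
F3 | step 9 | (E)-3-[2,4-bis(methoxymethoxy)phenyl]-1-[2-hydroxy-4-(methoxymethoxy)-3-SC-phenyl]prop-2-en-1-one | CC(C)=CC[C@H](Cc1c(OCOC)ccc(C(=O)/C=C/c2ccc(OCOC)cc2OCOC)c1O)[C@H](C)CO
F4 | step 9 | (2R)-2-[2,4-bis(methoxymethoxy)phenyl]-7-(methoxymethoxy)-8-SC-2,3-dihydro-4H-chromen-4-one | CC(C)=CC[C@H](Cc1c(OCOC)ccc2c1O[C@@H](c1ccc(OCOC)cc1OCOC)CC2=O)[C@H](C)CO
F5 | step 10 | 3,5-bis(methoxymethoxy)-4-SC-phenol | CC(C)=CC[C@H](Cc1c(OCOC)cc(O)cc1OCOC)[C@H](C)CO
F6 | step 10 | (2S,3R)-3-[4-methoxy-2,6-bis(methoxymethoxy)benzyl]-2,6-dimethylhept-5-en-1-ol | CC(C)=CC[C@H](Cc1c(OCOC)cc(OC)cc1OCOC)[C@H](C)CO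
F7 | step 10 | 1-[2-hydroxy-6-methoxy-4-(methoxymethoxy)-3-SC-phenyl]ethan-1-one | CC(C)=CC[C@H](Cc1c(OCOC)cc(OC)c(C(C)=O)c1O)[C@H](C)CO
F8 | step 10 | 5-methoxy-7-(methoxymethoxy)-8-SC-4H-chromen-4-one | CC(C)=CC[C@H](Cc1c(OCOC)cc(OC)c2c1OC=CC2=O)[C@H](C)CO
F9 | step 10 | (2S)-2-[2,4-bis(methoxymethoxy)phenyl]-5-methoxy-7-(methoxymethoxy)-8-SC-2,3-dihydro-4H-chromen-4-one | CC(C)=CC[C@H](Cc1c(OCOC)cc(OC)c2c1O[C@H](c1ccc(OCOC)cc1OCOC)CC2=O)[C@H](C)CO
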